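**Strategy.** The C3–C4 bond of the dihydropyran ring (O1, C2, C3, C4, C4a, C8a) joins two benzylic carbons: C4 on the trioxygenated ring A and C3 on the future quinone ring B. The pyran is therefore made by ring contraction. A 2,3,4,5-tetrahydro-1,4-benzoxazepine, in which an NH group bridges these two carbons, loses its nitrogen as N2 through an isodiazene, and the benzylic radical pair closes the chroman with the C3 configuration already in place. The seven-membered amine is assembled from a sulfinamide-derived chiral amine and formaldehyde (Pictet–Spengler closure onto ring A). MOM cleavage and Teuber oxidation of the resorcinol ring then give the hydroxyquinone.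

Key step: step 9

Remark: prenyl = 3-methylbut-2-en-1-yl, MOM = methoxymethyl; C3 is (R) in the target, the N-bearing carbon of 14–19 is also (R) (N > CH2O > aryl), and 7, 9, 12 and 18 are taken as purchasable.

Step 1
Reactants: 1 1,3-dimethoxybenzene; 2 1-bromo-3-methylbut-2-ene (prenyl bromide)
Product: 3 1,3-dimethoxy-2-prenylbenzene
Conditions: n-BuLi, THF, 0 °C to rt; then 2, CuI (cat.), −78 °C to rt
Reagents that add atoms: none
Why: Directed ortho-metalation between the two methoxy groups followed by copper-assisted SN2 allylation of the aryllithium should place the prenyl group at C2.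

Step 2
Reactants: 3 1,3-dimethoxy-2-prenylbenzene; 4 bis(pinacolato)diboron
Product: 6 3,5-dimethoxy-4-prenylphenol, via pinacol arylboronate 5 (not isolated)
Conditions: [Ir(OMe)(cod)]2 (cat.), dtbpy (cat.), THF, 80 °C; then H2O2, aq. NaOH, 0 °C
Reagents that add atoms: hydrogen peroxide OO
Why: Sterically controlled iridium-catalysed C–H borylation should take the only C–H without an ortho substituent (para to the prenyl group), and basic peroxide oxidation of the C–B bond gives the phenol without touching the unactivated trisubstituted alkene.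

Step 3
Reactants: 6 3,5-dimethoxy-4-prenylphenol; 7 2-chloro-N-methoxy-N-methylacetamide
Product: 8 2-(3,5-dimethoxy-4-prenylphenoxy)-N-methoxy-N-methylacetamide
Conditions: K2CO3, NaI (cat.), DMF, 60 °C
Reagents that add atoms: none
Why: Williamson etherification of the phenoxide with the activated α-chloroamide should be clean, since the Weinreb amide does not enolise under carbonate.

Step 4
Reactants: 9 1,3-bis(methoxymethoxy)benzene; 2 1-bromo-3-methylbut-2-ene
Product: 10 1,3-bis(methoxymethoxy)-2-prenylbenzene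
Conditions: n-BuLi, THF, 0 °C; then 2, CuI (cat.), −78 °C to rt
Reagents that add atoms: none
Why: Directed ortho-metalation at the position flanked by both MOM ethers, then allylation of the aryllithium, should install the ring-B prenyl group.

Step 5
Reactants: 10 1,3-bis(methoxymethoxy)-2-prenylbenzene; 8 2-(3,5-dimethoxy-4-prenylphenoxy)-N-methoxy-N-methylacetamide
Product: 11 1-[2,4-bis(methoxymethoxy)-3-prenylphenyl]-2-(3,5-dimethoxy-4-prenylphenoxy)ethan-1-one
Conditions: 10, n-BuLi, TMEDA, THF, 0 °C; then 8, −78 to 0 °C; aq. NH4Cl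
Reagents that add atoms: none
Why: A second MOM-directed ortho-lithiation (C4 of 10) and Weinreb ketone synthesis should stop at the ketone because the chelated tetrahedral adduct survives until work-up.

Step 6
Reactants: 11 1-[2,4-bis(methoxymethoxy)-3-prenylphenyl]-2-(3,5-dimethoxy-4-prenylphenoxy)ethan-1-one; 12 (S)-2-methylpropane-2-sulfinamide
Product: 14 (S)-N-{(1R)-1-[2,4-bis(methoxymethoxy)-3-prenylphenyl]-2-(3,5-dimethoxy-4-prenylphenoxy)ethyl}-2-methylpropane-2-sulfinamide, via N-sulfinyl ketimine 13 (not isolated)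
Conditions: Ti(OEt)4, THF, 65 °C; then NaBH4, −48 °C
Reagents that add atoms: none
Why: One-pot sulfinyl ketimine formation and NaBH4 reduction through the cyclic, sulfinyl-oxygen-bound transition state of the E-imine (aryl as the large group) should deliver hydride to the face that gives (R) at carbon under control of the (S)-sulfur centre.

Step 7
Reactants: 14 (S)-N-{(1R)-1-[2,4-bis(methoxymethoxy)-3-prenylphenyl]-2-(3,5-dimethoxy-4-prenylphenoxy)ethyl}-2-methylpropane-2-sulfinamide
Product: 15 (1R)-1-[2,4-bis(methoxymethoxy)-3-prenylphenyl]-2-(3,5-dimethoxy-4-prenylphenoxy)ethan-1-amine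
Conditions: HCl (4 M in dioxane, 2 equiv), MeOH, 0 °C; then aq. NaHCO3
Reagents that add atoms: none
Why: Acidic methanolysis of the S–N bond is fast at 0 °C, so the aryl MOM ethers and prenyl groups should survive, and the stereocentre is not involved.

Step 8
Reactants: 15 (1R)-1-[2,4-bis(methoxymethoxy)-3-prenylphenyl]-2-(3,5-dimethoxy-4-prenylphenoxy)ethan-1-amine
Product: 17 (3R)-3-[2,4-bis(methoxymethoxy)-3-prenylphenyl]-6,8-dimethoxy-7-prenyl-2,3,4,5-tetrahydro-1,4-benzoxazepine, via N-methylene imine 16 (not isolated)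
Conditions: (CH2O)n (1.05 equiv), AcOH (cat.), HFIP, 40 °C
Reagents that add atoms: formaldehyde C=O
Why: Pictet–Spengler-type 7-endo-trig closure of the iminium form of 16 onto the ring-A carbon that is ortho to the ether oxygen and ortho/para to the two methoxy groups should give a single regioisomer (both ortho carbons are equivalent) without touching C3.

Step 9
Reactants: 17 (3R)-3-[2,4-bis(methoxymethoxy)-3-prenylphenyl]-6,8-dimethoxy-7-prenyl-2,3,4,5-tetrahydro-1,4-benzoxazepine; 18 N-(benzyloxy)-N-(pivaloyloxy)-4-(trifluoromethyl)benzamide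
Product: 20 (3R)-3-[2,4-bis(methoxymethoxy)-3-prenylphenyl]-5,7-dimethoxy-6-prenylchromane, via isodiazene 19 (not isolated)
Conditions: 18 (1.5 equiv), THF, 45 °C
Reagents that add atoms: none
Why: The amine nitrogen attacks the electrophilic nitrogen of 18 with loss of pivalate, and the N-alkoxy hydrazide so formed expels benzyl 4-(trifluoromethyl)benzoate to give isodiazene 19, which loses N2 to a singlet pair of benzylic radicals at C3 and C4. The closest known reaction type is the nitrogen deletion of secondary amines through 1,1-diazenes, used for ring contraction of cyclic benzylic amines. The pyran ring closes by radical–radical recombination of this 1,6-diradical, so the seven-membered oxazepine contracts to the six-membered ring in the same operation that forms C3–C4. No new stereocentre is formed; C3 should keep the (R) configuration from step 6 because the O1–C8a–C4a tether holds the two radical centres in contact and recombination should outrun rotation about C2–C3 (net retention). The step needs coupling to win over disproportionation (hydrogen transfer from C2) and over stereomutation; both α-carbons are benzylic, which makes N2 loss fast at 45 °C, and the C4 radical has no β-hydrogen.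

Step 10
Reactants: 20 (3R)-3-[2,4-bis(methoxymethoxy)-3-prenylphenyl]-5,7-dimethoxy-6-prenylchromane
Product: 21 4-[(3R)-5,7-dimethoxy-6-prenylchroman-3-yl]-2-prenylbenzene-1,3-diol
Conditions: HCl (1 M in MeOH), rt
Reagents that add atoms: none
Why: Acetal exchange with methanol removes both MOM groups, and brief dilute acid at rt should avoid cyclisation of the ring-B prenyl group onto the new phenols (ring A has no free phenol).

Step 11
Reactants: 21 4-[(3R)-5,7-dimethoxy-6-prenylchroman-3-yl]-2-prenylbenzene-1,3-diol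
Product: 22 5-[(3R)-5,7-dimethoxy-6-prenylchroman-3-yl]-2-hydroxy-3-prenylcyclohexa-2,5-diene-1,4-dione (target)
Conditions: Fremy's salt (2.5 equiv), KH2PO4 buffer, acetone/H2O, rt
Reagents that add atoms: potassium nitrosodisulfonate (Fremy's salt) [K+].[K+].[O]N(S(=O)(=O)[O-])S(=O)(=O)[O-]
Why: Teuber oxidation of the resorcinol should oxygenate the only free activated carbon (C5', para to the 2'-OH) and give the 2-hydroxy-1,4-benzoquinone, while the fully etherified ring A, the prenyl groups and C3 are not affected.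

**Compound list**

1 | 1,3-dimethoxybenzene | COc1cccc(OC)c1 | starting material
2 | 1-bromo-3-methylbut-2-ene (prenyl bromide) | CC(C)=CCBr | starting material
3 | 1,3-dimethoxy-2-prenylbenzene | COc1cccc(OC)c1CC=C(C)C | intermediate
4 | bis(pinacolato)diboron | CC1(C)OB(OC1(C)C)B1OC(C)(C)C(C)(C)O1 | starting material
5 | 2-(3,5-dimethoxy-4-prenylphenyl)-4,4,5,5-tetramethyl-1,3,2-dioxaborolane | COc1cc(B2OC(C)(C)C(C)(C)O2)cc(OC)c1CC=C(C)C | intermediate
6 | 3,5-dimethoxy-4-prenylphenol | COc1cc(O)cc(OC)c1CC=C(C)C | intermediate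
7 | 2-chloro-N-methoxy-N-methylacetamide | CON(C)C(=O)CCl | starting material
8 | 2-(3,5-dimethoxy-4-prenylphenoxy)-N-methoxy-N-methylacetamide | COc1cc(OCC(=O)N(C)OC)cc(OC)c1CC=C(C)C | intermediate
9 | 1,3-bis(methoxymethoxy)benzene | COCOc1cccc(OCOC)c1 | starting material
10 | 1,3-bis(methoxymethoxy)-2-prenylbenzene | COCOc1cccc(OCOC)c1CC=C(C)C | intermediate
11 | 1-[2,4-bis(methoxymethoxy)-3-prenylphenyl]-2-(3,5-dimethoxy-4-prenylphenoxy)ethan-1-one | COCOc1ccc(C(=O)COc2cc(OC)c(CC=C(C)C)c(OC)c2)c(OCOC)c1CC=C(C)C | intermediate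
12 | (S)-2-methylpropane-2-sulfinamide | CC(C)(C)[S@](=O)N | starting material
13 | (S)-N-sulfinyl ketimine of 11 (C=N geometry not fixed) | CC(C)(C)[S@](=O)N=C(COc1cc(OC)c(CC=C(C)C)c(OC)c1)c1ccc(OCOC)c(CC=C(C)C)c1OCOC | intermediate
14 | (S)-N-{(1R)-1-[2,4-bis(methoxymethoxy)-3-prenylphenyl]-2-(3,5-dimethoxy-4-prenylphenoxy)ethyl}-2-methylpropane-2-sulfinamide | CC(C)(C)[S@](=O)N[C@H](c1ccc(OCOC)c(CC=C(C)C)c1OCOC)COc1cc(OC)c(CC=C(C)C)c(OC)c1 | intermediate
15 | (1R)-1-[2,4-bis(methoxymethoxy)-3-prenylphenyl]-2-(3,5-dimethoxy-4-prenylphenoxy)ethan-1-amine | N[C@H](c1ccc(OCOC)c(CC=C(C)C)c1OCOC)COc1cc(OC)c(CC=C(C)C)c(OC)c1 | intermediate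
16 | N-methylene imine of 15 | C=N[C@H](c1ccc(OCOC)c(CC=C(C)C)c1OCOC)COc1cc(OC)c(CC=C(C)C)c(OC)c1 | intermediate
17 | (3R)-3-[2,4-bis(methoxymethoxy)-3-prenylphenyl]-6,8-dimethoxy-7-prenyl-2,3,4,5-tetrahydro-1,4-benzoxazepine | COCOc1ccc([C@H]2NCc3c(OC)c(CC=C(C)C)c(OC)cc3OC2)c(OCOC)c1CC=C(C)C | intermediate
18 | N-(benzyloxy)-N-(pivaloyloxy)-4-(trifluoromethyl)benzamide | CC(C)(C)C(=O)ON(OCc1ccccc1)C(=O)c1ccc(cc1)C(F)(F)F | starting material
19 | isodiazene (N4=N) of 17 | COCOc1ccc([C@H]2[N+](=[N-])Cc3c(OC)c(CC=C(C)C)c(OC)cc3OC2)c(OCOC)c1CC=C(C)C | intermediate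
20 | (3R)-3-[2,4-bis(methoxymethoxy)-3-prenylphenyl]-5,7-dimethoxy-6-prenylchromane | COCOc1ccc([C@H]2Cc3c(OC)c(CC=C(C)C)c(OC)cc3OC2)c(OCOC)c1CC=C(C)C | intermediate
21 | 4-[(3R)-5,7-dimethoxy-6-prenylchroman-3-yl]-2-prenylbenzene-1,3-diol | COc1cc2c(c(OC)c1CC=C(C)C)C[C@H](c1ccc(O)c(CC=C(C)C)c1O)CO2 | intermediate
22 | 5-[(3R)-5,7-dimethoxy-6-prenylchroman-3-yl]-2-hydroxy-3-prenylcyclohexa-2,5-diene-1,4-dione | COc1cc2c(c(OC)c1CC=C(C)C)C[C@H](C1=CC(=O)C(O)=C(CC=C(C)C)C1=O)CO2 | target

**Step count.** Total: 11 steps. Longest linear sequence: 10 steps (1, 2, 3, 5, 6, 7, 8, 9, 10, 11).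

**Steps most likely to fail**

Step 9. The radical pair may lose the C3 configuration by rotation about C2–C3 before it recombines, or may disproportionate by hydrogen transfer from C2 instead of coupling. The fallback sets out from ketone 11 and returns at 20, building the pyran directly with known reactions:
- Wittig methylenation (Ph3P=CH2, THF) would give the allyl aryl ether 1-[3-(3,5-dimethoxy-4-prenylphenoxy)prop-1-en-2-yl]-2,4-bis(methoxymethoxy)-3-prenylbenzene F1.
- Aromatic Claisen rearrangement (N,N-diethylaniline, 180 °C) would move the allyl unit to the free ortho carbon and give 2-{2-[2,4-bis(methoxymethoxy)-3-prenylphenyl]prop-2-en-1-yl}-3,5-dimethoxy-4-prenylphenol F2.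
- Copper-catalysed enantioselective protoboration of the 1,1-disubstituted aryl alkene (chiral NHC–CuCl, NaOt-Bu, B2pin2, MeOH; ligand enantiomer chosen for (R)) would set C3 in the boronate (R)-2-{2-[2,4-bis(methoxymethoxy)-3-prenylphenyl]-3-(pinacolboryl)propyl}-3,5-dimethoxy-4-prenylphenol F3. The prenyl alkenes are unreactive under these conditions.
- Oxidation (NaBO3, THF/H2O) would give (2R)-2-[2,4-bis(methoxymethoxy)-3-prenylphenyl]-3-(6-hydroxy-2,4-dimethoxy-3-prenylphenyl)propan-1-ol F4.
- Mitsunobu etherification (PPh3, DIAD, THF) of phenol and primary alcohol would close the ring to 20.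

Step 8. The seven-membered closure may be too slow, so that the formaldimine oligomerises, or the product amine may be aminomethylated a second time. The fallback sets out from amine 15 and returns at 17:
- 2-Nitrobenzenesulfonyl chloride and Et3N (CH2Cl2) would give N-{(1R)-1-[2,4-bis(methoxymethoxy)-3-prenylphenyl]-2-(3,5-dimethoxy-4-prenylphenoxy)ethyl}-2-nitrobenzenesulfonamide F5.
- Paraformaldehyde with catalytic TsOH (CH2Cl2, rt) would form the much more electrophilic N-sulfonyliminium ion, which closes to (3R)-3-[2,4-bis(methoxymethoxy)-3-prenylphenyl]-6,8-dimethoxy-4-(2-nitrophenylsulfonyl)-7-prenyl-2,3,4,5-tetrahydro-1,4-benzoxazepine F6. This product cannot react further.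
- Thiophenol and K2CO3 (DMF) would remove the sulfonyl group and give 17.

Step 6. Facial selectivity of the hydride addition may be poor if the ketimine is not a single E isomer or if the ether oxygen chelates the metal. The fallback sets out from ketone 11 and returns at amine 15:
- Transfer hydrogenation (RuCl(p-cymene)(TsDPEN), enantiomer chosen for the (S)-carbinol, HCO2H/Et3N) would give (1S)-1-[2,4-bis(methoxymethoxy)-3-prenylphenyl]-2-(3,5-dimethoxy-4-prenylphenoxy)ethan-1-ol F7.
- Mitsunobu azidation with inversion (DPPA, DIAD, PPh3, THF, 0 °C) would give (1R)-1-azido-1-[2,4-bis(methoxymethoxy)-3-prenylphenyl]-2-(3,5-dimethoxy-4-prenylphenoxy)ethane F8.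
- Staudinger reduction (PPh3, THF/H2O) would give 15.

**Further compounds**

F1 | step 9 | 1-[3-(3,5-dimethoxy-4-prenylphenoxy)prop-1-en-2-yl]-2,4-bis(methoxymethoxy)-3-prenylbenzene | C=C(COc1cc(OC)c(CC=C(C)C)c(OC)c1)c1ccc(OCOC)c(CC=C(C)C)c1OCOC
F2 | step 9 | 2-{2-[2,4-bis(methoxymethoxy)-3-prenylphenyl]prop-2-en-1-yl}-3,5-dimethoxy-4-prenylphenol | C=C(Cc1c(O)cc(OC)c(CC=C(C)C)c1OC)c1ccc(OCOC)c(CC=C(C)C)c1OCOC
F3 | step 9 | (R)-2-{2-[2,4-bis(methoxymethoxy)-3-prenylphenyl]-3-(4,4,5,5-tetramethyl-1,3,2-dioxaborolan-2-yl)propyl}-3,5-dimethoxy-4-prenylphenol | Oc1cc(OC)c(CC=C(C)C)c(OC)c1C[C@H](c1ccc(OCOC)c(CC=C(C)C)c1OCOC)CB1OC(C)(C)C(C)(C)O1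
F4 | step 9 | (2R)-2-[2,4-bis(methoxymethoxy)-3-prenylphenyl]-3-(6-hydroxy-2,4-dimethoxy-3-prenylphenyl)propan-1-ol | Oc1cc(OC)c(CC=C(C)C)c(OC)c1C[C@H](c1ccc(OCOC)c(CC=C(C)C)c1OCOC)CO
F5 | step 8 | N-{(1R)-1-[2,4-bis(methoxymethoxy)-3-prenylphenyl]-2-(3,5-dimethoxy-4-prenylphenoxy)ethyl}-2-nitrobenzenesulfonamide | O=S(=O)(N[C@H](c1ccc(OCOC)c(CC=C(C)C)c1OCOC)COc1cc(OC)c(CC=C(C)C)c(OC)c1)c1ccccc1[N+](=O)[O-]
F6 | step 8 | (3R)-3-[2,4-bis(methoxymethoxy)-3-prenylphenyl]-6,8-dimethoxy-4-(2-nitrophenylsulfonyl)-7-prenyl-2,3,4,5-tetrahydro-1,4-benzoxazepine | COCOc1ccc([C@H]2N(S(=O)(=O)c3ccccc3[N+](=O)[O-])Cc3c(OC)c(CC=C(C)C)c(OC)cc3OC2)c(OCOC)c1CC=C(C)C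
F7 | step 6 | (1S)-1-[2,4-bis(methoxymethoxy)-3-prenylphenyl]-2-(3,5-dimethoxy-4-prenylphenoxy)ethan-1-ol | O[C@@H](c1ccc(OCOC)c(CC=C(C)C)c1OCOC)COc1cc(OC)c(CC=C(C)C)c(OC)c1
F8 | step 6 | (1R)-1-azido-1-[2,4-bis(methoxymethoxy)-3-prenylphenyl]-2-(3,5-dimethoxy-4-prenylphenoxy)ethane | [N-]=[N+]=N[C@H](c1ccc(OCOC)c(CC=C(C)C)c1OCOC)COc1cc(OC)c(CC=C(C)C)c(OC)c1
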